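**Assumption:** the target has no stereocentre and no configurationally stable axis, so it is achiral and "single enantiomer" needs no stereocontrol.

## Retrosynthetic overview

1. The target comes from a fully masked flavone by one BCl3 operation (5‑OMe → 5‑OH; OCH2O → catechol).
2. Key disconnection C2–C1′: the chromone C2, natively the electrophilic β‑carbon of the enone, is used as a nucleophile. The C2‑zincated 3‑methoxychromone is a β‑acylvinyl / α‑alkoxyvinyl anion (homoenolate‑type d3, masked acyl anion). It is joined to the electrophilic C–Br carbon of the B‑ring bromide.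
3. 3,5,6,7,8‑Pentamethoxychromone comes from an o‑hydroxy‑ω‑methoxyacetophenone plus a one‑carbon unit. The ketone comes from pentamethoxybenzene and methoxyacetyl chloride, and pentamethoxybenzene from 2,6‑dimethoxy‑1,4‑benzoquinone.
4. The B‑ring bromide comes from sesamol by O‑methylation and bromination.
5. Ring order: A ring aromatised from the quinone first, pyranone C ring closed second, B ring attached last.

## Route

Step 1
Reactants: 1 2,6-dimethoxy-1,4-benzoquinone
Product: 2 3,5-dimethoxybenzene-1,2,4-triyl triacetate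
Conditions: Ac2O, cat. conc. H2SO4, 25–40 °C; ice-water
Reagents that add atoms: acetic anhydride CC(=O)OC(C)=O
Why: Thiele–Winter acetoxylation: the acid-activated, symmetric quinone takes up acetate at its free ring carbon, aromatises and is peracetylated, which installs the fifth ring oxygen as a single isomer.

Step 2
Reactants: 2 3,5-dimethoxybenzene-1,2,4-triyl triacetate
Product: 4 pentamethoxybenzene, via free triol 3 (not isolated)
Conditions: Me2SO4, aq NaOH, cat. Na2S2O4, MeOH, N2, 0 → 50 °C
Reagents that add atoms: dimethyl sulfate COS(=O)(=O)OC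
Why: Saponification of the aryl acetates and Williamson O-methylation in one pot under oxygen-free, reducing conditions avoids isolating the air-sensitive triol.

Step 3
Reactants: 4 pentamethoxybenzene
Product: 6 1-(2-hydroxy-3,4,5,6-tetramethoxyphenyl)-2-methoxyethan-1-one, via pentamethoxyphenyl ketone 5 (not isolated)
Conditions: MeOCH2COCl (1.2 equiv), AlCl3 (2.5 equiv), Et2O, 0 °C → rt; aqueous work-up
Reagents that add atoms: methoxyacetyl chloride COCC(Cl)=O
Why: Friedel–Crafts acylation at the only free position of the symmetric arene, then chelation-controlled AlCl3 demethylation of one of the two equivalent ortho methoxy groups, gives a single o-hydroxy ketone.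

Step 4
Reactants: 6 1-(2-hydroxy-3,4,5,6-tetramethoxyphenyl)-2-methoxyethan-1-one
Product: 8 3,5,6,7,8-pentamethoxy-4H-chromen-4-one, via enaminone 7 (not isolated)
Conditions: DMF-DMA (3 equiv), toluene, 100 °C; then AcOH, 60 °C
Reagents that add atoms: N,N-dimethylformamide dimethyl acetal COC(OC)N(C)C
Why: Enaminone chromone synthesis: condensation at the activated α-methylene, then acid-promoted intramolecular O-addition and loss of dimethylamine, closes the pyranone with the 3-OMe in place and C2–H free.

Step 5
Reactants: 9 sesamol (1,3-benzodioxol-5-ol)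
Product: 10 5-methoxy-1,3-benzodioxole
Conditions: MeI, K2CO3, acetone, reflux
Reagents that add atoms: iodomethane CI
Why: Williamson ether synthesis on the only phenol.

Step 6
Reactants: 10 5-methoxy-1,3-benzodioxole
Product: 11 5-bromo-6-methoxy-1,3-benzodioxole
Conditions: NBS, MeCN, 0 °C → rt
Reagents that add atoms: N-bromosuccinimide O=C1CCC(=O)N1Br
Why: Electrophilic aromatic bromination goes to C6, which is ortho to OMe, para to a dioxole oxygen and unhindered, setting the 2′-OMe/4′,5′-dioxy pattern of the B ring.

Step 7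
Reactants: 8 3,5,6,7,8-pentamethoxy-4H-chromen-4-one; 11 5-bromo-6-methoxy-1,3-benzodioxole
Product: 13 3,5,6,7,8-pentamethoxy-2-(6-methoxy-1,3-benzodioxol-5-yl)-4H-chromen-4-one, via chromon-2-ylzinc chloride 12 (not isolated)
Conditions: TMPZnCl·LiCl (1.2 equiv), THF, 25 °C, 1 h; then 11 (0.85 equiv), Pd(OAc)2 (2 mol %), SPhos (4 mol %), 50 °C
Reagents that add atoms: none
Why: Directed C2–H zincation (the only ring C–H of 8, acidified by O1 and flanked by 3-OMe) turns the normally electrophilic enone β-carbon into a β-acylvinyl/α-alkoxyvinyl nucleophile (homoenolate-type d3, masked acyl anion), and Negishi cross-coupling joins it to the electrophilic C–Br carbon of 11; the non-nucleophilic amide base and the organozinc leave the C4 ketone untouched, and no stereocentre is formed.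

Step 8
Reactants: 13 3,5,6,7,8-pentamethoxy-2-(6-methoxy-1,3-benzodioxol-5-yl)-4H-chromen-4-one
Product: 14 5,4',5'-trihydroxy-3,6,7,8,2'-pentamethoxyflavone
Conditions: BCl3 (1 M in CH2Cl2, 6 equiv), CH2Cl2, −78 °C → rt; then THF/aq HCl, 40 °C
Reagents that add atoms: none
Why: Lewis-acid ether cleavage: BCl3 removes the peri 5-OMe through the six-membered C4=O chelate and opens the methylenedioxy acetal, both far faster than the unactivated 3-, 6-, 7-, 8- and 2′-methyl ethers, and the hydrolytic work-up frees the catechol.

## Compound list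

1 | 2,6-dimethoxy-1,4-benzoquinone | COC1=CC(=O)C=C(OC)C1=O | starting material
2 | 3,5-dimethoxybenzene-1,2,4-triyl triacetate | COc1cc(OC(C)=O)c(OC(C)=O)c(OC)c1OC(C)=O | intermediate
3 | 3,5-dimethoxybenzene-1,2,4-triol | COc1cc(O)c(O)c(OC)c1O | intermediate
4 | pentamethoxybenzene | COc1cc(OC)c(OC)c(OC)c1OC | intermediate
5 | 2-methoxy-1-(2,3,4,5,6-pentamethoxyphenyl)ethan-1-one | COCC(=O)c1c(OC)c(OC)c(OC)c(OC)c1OC | intermediate
6 | 1-(2-hydroxy-3,4,5,6-tetramethoxyphenyl)-2-methoxyethan-1-one | COCC(=O)c1c(O)c(OC)c(OC)c(OC)c1OC | intermediate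
7 | (Z)-3-(dimethylamino)-1-(2-hydroxy-3,4,5,6-tetramethoxyphenyl)-2-methoxyprop-2-en-1-one (either alkene isomer cyclises) | CO/C(=C\N(C)C)C(=O)c1c(O)c(OC)c(OC)c(OC)c1OC | intermediate
8 | 3,5,6,7,8-pentamethoxy-4H-chromen-4-one | COc1coc2c(OC)c(OC)c(OC)c(OC)c2c1=O | intermediate
9 | sesamol (1,3-benzodioxol-5-ol) | Oc1ccc2OCOc2c1 | starting material
10 | 5-methoxy-1,3-benzodioxole | COc1ccc2OCOc2c1 | intermediate
11 | 5-bromo-6-methoxy-1,3-benzodioxole | COc1cc2OCOc2cc1Br | intermediate
12 | (3,5,6,7,8-pentamethoxy-4-oxo-4H-chromen-2-yl)zinc chloride (LiCl complex) | COc1c([Zn]Cl)oc2c(OC)c(OC)c(OC)c(OC)c2c1=O | intermediate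
13 | 3,5,6,7,8-pentamethoxy-2-(6-methoxy-1,3-benzodioxol-5-yl)-4H-chromen-4-one | COc1cc2OCOc2cc1-c1oc2c(OC)c(OC)c(OC)c(OC)c2c(=O)c1OC | intermediate
14 | 5,4',5'-trihydroxy-3,6,7,8,2'-pentamethoxyflavone | COc1cc(O)c(O)cc1-c1oc2c(OC)c(OC)c(OC)c(O)c2c(=O)c1OC | target

## Step count and risks

Total steps: 8. Longest linear sequence: 6 (steps 1, 2, 3, 4, 7, 8); steps 5 and 6 form the two-step B-ring branch.

**Step 7 (key coupling).** The risk is sluggish transmetalation or reductive elimination between an electron-poor, ortho-substituted alkenylzinc and an electron-rich, ortho-substituted aryl bromide; incomplete zincation is the lesser risk. The fallback sets out from 8 and 11 and comes back at 13, with the roles of the partners inverted. Chromone 8 is zincated as before to 12 and quenched with I2 (THF, 0 °C) to give 2-iodo-3,5,6,7,8-pentamethoxy-4H-chromen-4-one F1. Bromide 11 undergoes Miyaura borylation (B2pin2, Pd(dppf)Cl2, KOAc, dioxane, 90 °C) to give 2-(6-methoxy-1,3-benzodioxol-5-yl)-4,4,5,5-tetramethyl-1,3,2-dioxaborolane F2. Suzuki–Miyaura coupling of the two (Pd(dppf)Cl2, K2CO3, dioxane/H2O, 80 °C) then delivers 13; oxidative addition into the 2-iodochromone is easy, and the umpoled C2–metal is still what functionalises C2.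

**Step 8 (global BCl3 unmasking).** The risk is that the acetal needs room temperature and excess BCl3, which may start to cleave the 3- or 6-OMe, or that acetal cleavage stays incomplete. The fallback sets out from 11 and comes back at 14, moving the acetal cleavage to a simple early compound and changing the catechol protection. BCl3 (CH2Cl2, 0 °C → rt) on 11 gives 4-bromo-5-methoxybenzene-1,2-diol F3. BnBr/K2CO3 (DMF, 60 °C) gives 1,2-bis(benzyloxy)-4-bromo-5-methoxybenzene F4. Negishi coupling of F4 with zinc reagent 12 (made from 8 as in step 7) gives 2-[4,5-bis(benzyloxy)-2-methoxyphenyl]-3,5,6,7,8-pentamethoxy-4H-chromen-4-one F5. BCl3 with pentamethylbenzene (CH2Cl2, −78 → 0 °C) then removes both benzyl groups and the chelated 5-OMe under much milder conditions to give 14.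

**Step 3 (Friedel–Crafts acylation with in-situ mono-demethylation).** The risk is over-demethylation, or cleavage of the ω-methoxy group by AlCl3 chelated to the α-alkoxy ketone. The fallback sets out from 4 and comes back at 6, separating C–C bond formation from demethylation. The ring C–H flanked by two methoxy groups is lithiated (n-BuLi, THF, 0 °C) to give (2,3,4,5,6-pentamethoxyphenyl)lithium F6. This is acylated with N-methoxy-N-methyl-2-methoxyacetamide (−78 °C → rt) to ketone 5, isolated this time. BCl3 (1.1 equiv, CH2Cl2, −78 → 0 °C) then removes one of the two equivalent ortho methyl groups to give 6.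

## Further compounds

F1 | step 7 | 2-iodo-3,5,6,7,8-pentamethoxy-4H-chromen-4-one | COc1c(I)oc2c(OC)c(OC)c(OC)c(OC)c2c1=O
F2 | step 7 | 2-(6-methoxy-1,3-benzodioxol-5-yl)-4,4,5,5-tetramethyl-1,3,2-dioxaborolane | COc1cc2OCOc2cc1B1OC(C)(C)C(C)(C)O1
F3 | step 8 | 4-bromo-5-methoxybenzene-1,2-diol | COc1cc(O)c(O)cc1Br
F4 | step 8 | 1,2-bis(benzyloxy)-4-bromo-5-methoxybenzene | COc1cc(OCc2ccccc2)c(OCc2ccccc2)cc1Br
F5 | step 8 | 2-[4,5-bis(benzyloxy)-2-methoxyphenyl]-3,5,6,7,8-pentamethoxy-4H-chromen-4-one | COc1cc(OCc2ccccc2)c(OCc2ccccc2)cc1-c1oc2c(OC)c(OC)c(OC)c(OC)c2c(=O)c1OC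
F6 | step 3 | (2,3,4,5,6-pentamethoxyphenyl)lithium | [Li]c1c(OC)c(OC)c(OC)c(OC)c1OC
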